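**Retrosynthetic overview**
- The pivotal bond is the tertiary alkyl C–O bond of ring D. Cleaving it (cycloetherification) together with the adjoining Prins bond of ring C opens the cage to the bicyclic hydroxy-enedione 11, which is stored as its vinylogous methyl ester 10.
- 10 comes from a catalytic asymmetric Diels–Alder reaction (ring B) of (E)-β-ocimene 9 with the hydroxy-methoxy-quinone 8.
- In 8 one oxygen is free (to steer the cycloaddition) and one is methylated (to become the ring-D oxygen). This pattern comes from regioselective hydrolysis of dimethoxyquinone 5, then C-geranylation.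
- 5 comes from 1,2,3,5-tetramethoxybenzene 1 by lithiation/prenylation and oxidative demethylation.
- Ring order: A (from the arene), then B (Diels–Alder), then C and D together (Prins/cycloetherification).

Prenyl = 3-methylbut-2-en-1-yl; geranyl = (2E)-3,7-dimethylocta-2,6-dien-1-yl.

Assumption: the ligand in step 5 is used as whichever enantiomer delivers the configuration drawn.
Assumption: 9 is used as commercial E-enriched β-ocimene; the Z isomer cannot reach the s-cis conformation and stays behind unchanged.

**Step 1**
Reactants: 1 1,2,3,5-tetramethoxybenzene; 2 prenyl bromide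
Product: 4 1,2,3,5-tetramethoxy-4-prenylbenzene, via aryllithium 3 (not isolated)
Conditions: n-BuLi, TMEDA, THF, 0 °C; then CuBr·SMe2 (10 mol%), 2, −78 → 23 °C
Reagents that add atoms: none
Why: Directed ortho-lithiation at the C–H flanked by two methoxy groups followed by copper-assisted SN2 allylation of the aryllithium gives the linear prenyl arene; no stereocentre is formed.

**Step 2**
Reactants: 4 1,2,3,5-tetramethoxy-4-prenylbenzene
Product: 5 2,6-dimethoxy-3-prenyl-1,4-benzoquinone
Conditions: (NH4)2Ce(NO3)6 (2.5 equiv), MeCN/H2O 2:1, 0 °C, 15 min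
Reagents that add atoms: water, O
Why: Oxidative demethylation of the para-dimethoxy pair by tetravalent cerium gives the p-quinone, water supplying both carbonyl oxygens; the isolated prenyl alkene survives the short, cold exposure.

**Step 3**
Reactants: 5 2,6-dimethoxy-3-prenyl-1,4-benzoquinone
Product: 6 2-hydroxy-6-methoxy-5-prenyl-1,4-benzoquinone
Conditions: NaOH (2 equiv), THF/H2O, 0 → 23 °C; then 1 M HCl
Reagents that add atoms: sodium hydroxide, [Na+].[OH-]
Why: Vinylogous ester saponification (addition–elimination) is faster at C6, whose neighbour C5 carries only H, than at C2, which is flanked by the prenyl group, and the vinylogous carboxylate formed resists a second hydrolysis.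

**Step 4**
Reactants: 6 2-hydroxy-6-methoxy-5-prenyl-1,4-benzoquinone; 7 geranyl bromide
Product: 8 3-geranyl-2-hydroxy-6-methoxy-5-prenyl-1,4-benzoquinone
Conditions: LiH, DMSO, 23 °C; then 7, 23 → 40 °C
Reagents that add atoms: none
Why: C-alkylation of the ambident hydroxyquinone anion at C3, its only nucleophilic carbon, by SN2 displacement on the allylic bromide (the alkylation used to make lapachol from lawsone) keeps the E alkene; moderate yield is expected because O-alkylation competes.

**Step 5**
Reactants: 8 3-geranyl-2-hydroxy-6-methoxy-5-prenyl-1,4-benzoquinone; 9 (E)-β-ocimene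
Product: 10 (4aR,5S,8aR)-8a-geranyl-4a-hydroxy-3-methoxy-6-methyl-2,5-diprenyl-4a,5,8,8a-tetrahydronaphthalene-1,4-dione
Conditions: 3,3′-diphenyl-1,1′-bi-2-naphthol (20 mol%, the enantiomer that leads to the 4aR,5S,8aR adduct), BH3·THF (20 mol%), CH2Cl2, 23 °C, 1 h; then 8, −40 °C; 9 (3 equiv), −40 → −20 °C, 48 h; pH 7 buffer
Reagents that add atoms: none
Why: Proposed new method: an exchange-catalytic chiral spiroborate Diels–Alder reaction in which the acidic 2-OH of 8 binds covalently to the binaphtholate boron and the neighbouring C1=O closes a five-membered chelate; the chelate makes the hydroxyl a weak π-donor and activates C1=O, so the OH/geranyl alkene (C2=C3) rather than the OMe/prenyl alkene is the dienophile and C3 takes the unsubstituted diene terminus, one 3-phenyl group covers one face so that 9 adds endo to the open face and sets C8a (R), C4a (R) and C5 (S) in one event, and the catalyst turns over because the tertiary alkoxide of 10 is displaced from boron by the more acidic enol OH of the next molecule of 8; the closest known reaction type is the stoichiometric chiral binaphthol–boron-templated Diels–Alder reaction of peri-hydroxy naphthoquinones, here moved to a 2-hydroxy-1,4-benzoquinone with a fully substituted dienophile and made catalytic.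

**Step 6**
Reactants: 10 (4aR,5S,8aR)-8a-geranyl-4a-hydroxy-3-methoxy-6-methyl-2,5-diprenyl-4a,5,8,8a-tetrahydronaphthalene-1,4-dione
Product: 12 target tetracycle, via enol 11 (not isolated)
Conditions: 1 M HCl (aq)/THF 1:4, 23 °C, 3 h; then 50 °C
Reagents that add atoms: water, O
Why: Acid hydrolysis of the vinylogous methyl ester frees the C3 enol oxygen, the C4 ketone is then attacked by the trisubstituted alkene of the C5 prenyl chain (Prins reaction, ring C) on the face that carries the tether, and the tertiary cation is captured by the enol oxygen (cycloetherification, the ring-D C–O bond); the cis-fused cage allows only the diastereomer with both tertiary OH groups cis, which fixes the last two stereocentres.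

**Compound list**
1 | 1,2,3,5-tetramethoxybenzene | COc1cc(OC)c(OC)c(OC)c1 | starting material
2 | prenyl bromide (1-bromo-3-methylbut-2-ene) | CC(C)=CCBr | starting material
3 | (2,3,4,6-tetramethoxyphenyl)lithium | [Li]c1c(OC)cc(OC)c(OC)c1OC | intermediate
4 | 1,2,3,5-tetramethoxy-4-prenylbenzene | COc1cc(OC)c(OC)c(OC)c1CC=C(C)C | intermediate
5 | 2,6-dimethoxy-3-prenyl-1,4-benzoquinone | COC1=CC(=O)C(CC=C(C)C)=C(OC)C1=O | intermediate
6 | 2-hydroxy-6-methoxy-5-prenyl-1,4-benzoquinone | OC1=CC(=O)C(CC=C(C)C)=C(OC)C1=O | intermediate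
7 | geranyl bromide ((2E)-1-bromo-3,7-dimethylocta-2,6-diene) | CC(C)=CCC/C(C)=C/CBr | starting material
8 | 3-geranyl-2-hydroxy-6-methoxy-5-prenyl-1,4-benzoquinone | CC(C)=CCC/C(C)=C/CC1=C(O)C(=O)C(OC)=C(CC=C(C)C)C1=O | intermediate
9 | (E)-β-ocimene ((3E)-3,7-dimethylocta-1,3,6-triene) | C=C/C(C)=C/CC=C(C)C | starting material
10 | (4aR,5S,8aR)-8a-geranyl-4a-hydroxy-3-methoxy-6-methyl-2,5-diprenyl-4a,5,8,8a-tetrahydronaphthalene-1,4-dione (cis-fused; C5 chain on the same face as C4) | CC(C)=CCC/C(C)=C/C[C@@]12CC=C(C)[C@H](CC=C(C)C)[C@]1(O)C(=O)C(OC)=C(CC=C(C)C)C2=O | intermediate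
11 | (4aR,5S,8aR)-8a-geranyl-3,4a-dihydroxy-6-methyl-2,5-diprenyl-4a,5,8,8a-tetrahydronaphthalene-1,4-dione | CC(C)=CCC/C(C)=C/C[C@@]12CC=C(C)[C@H](CC=C(C)C)[C@]1(O)C(=O)C(O)=C(CC=C(C)C)C2=O | intermediate
12 | target tetracycle: ring A cyclohex-2-enone (prenyl on the α-carbon, ring-D oxygen on the β-carbon), ring B 4-methylcyclohexene, ring C cyclopentane, ring D 2,2-dimethyltetrahydrofuran; geranyl-bearing quaternary carbon R, both carbinol carbons R, both ring-fusion CH carbons S; geranyl, both OH and both ring-fusion H on the convex face | CC(C)=CCC/C(C)=C/C[C@]12CC=C(C)[C@@H]3C[C@@H]4C(C)(C)OC(=C(CC=C(C)C)C1=O)[C@]4(O)[C@@]32O | target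

**Step count**
Total steps: 6. Longest linear sequence: 6 (1 → 4 → 5 → 6 → 8 → 10 → 12).

**Steps most likely to fail and fallbacks**

Step 5 (the proposed catalysis) is the most uncertain step. The boron chelate may not turn over, the methoxy-bearing alkene may compete, the face selectivity is untested, and the boron-bound ketone may undergo a premature ene closure with the pendant alkene. The fallback uses only known reactions and sets out from 8. Acetylation (Ac2O, pyridine) gives 2-acetoxy-3-geranyl-6-methoxy-5-prenyl-1,4-benzoquinone F1, whose acetoxy-bearing alkene is the only one not deactivated by a strong donor oxygen. Heating F1 with 9 in toluene at 90 °C gives the racemic endo adduct, that is the (4aR,5S,8aR) adduct acetate F2 together with its mirror image, the (4aS,5R,8aS) adduct acetate F3. Preparative chromatography on a chiral stationary phase removes F3, and K2CO3/MeOH at 0 °C cleaves the acetate of F2, which comes back to the route at 10.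

Step 4 can fail through O-alkylation and double alkylation of the ambident anion. The fallback sets out from 6 and replaces the SN2 alkylation by a Tsuji–Trost allylation. Geranyl methyl carbonate F4 (from geraniol and methyl chloroformate) is ionised by Pd(PPh3)4 (5 mol%, THF, 40 °C), the methoxide released deprotonates 6, and the soft vinylogous carboxylate attacks the unsubstituted terminus of the allyl complex of zerovalent palladium through carbon. It comes back at 8.

Step 3 can fail if hydroxide does not discriminate between the two methoxy groups of 5. The fallback removes the question by hydrolysing a symmetric quinone, and sets out from 1. Oxidation with (NH4)2Ce(NO3)6 gives 2,6-dimethoxy-1,4-benzoquinone F5, and NaOH gives 2-hydroxy-6-methoxy-1,4-benzoquinone F6 as the only possible mono-hydrolysis product. C-alkylation with 7 as in step 4 gives 3-geranyl-2-hydroxy-6-methoxy-1,4-benzoquinone F7, and Na2S2O4 reduces it to 3-geranyl-6-methoxybenzene-1,2,4-triol F8. Friedel–Crafts prenylation at the single free ring position (2-methylbut-3-en-2-ol, BF3·OEt2, dioxane) gives 3-geranyl-6-methoxy-5-prenylbenzene-1,2,4-triol F9, and Ag2O reoxidises it to come back at 8.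

**Further compounds**
F1 | step 5 | 2-acetoxy-3-geranyl-6-methoxy-5-prenyl-1,4-benzoquinone | CC(C)=CCC/C(C)=C/CC1=C(OC(C)=O)C(=O)C(OC)=C(CC=C(C)C)C1=O
F2 | step 5 | (4aR,5S,8aR)-8a-geranyl-3-methoxy-6-methyl-1,4-dioxo-2,5-diprenyl-4a,5,8,8a-tetrahydronaphthalen-4a-yl acetate | CC(C)=CCC/C(C)=C/C[C@@]12CC=C(C)[C@H](CC=C(C)C)[C@]1(OC(C)=O)C(=O)C(OC)=C(CC=C(C)C)C2=O
F3 | step 5 | (4aS,5R,8aS)-8a-geranyl-3-methoxy-6-methyl-1,4-dioxo-2,5-diprenyl-4a,5,8,8a-tetrahydronaphthalen-4a-yl acetate | CC(C)=CCC/C(C)=C/C[C@]12CC=C(C)[C@@H](CC=C(C)C)[C@@]1(OC(C)=O)C(=O)C(OC)=C(CC=C(C)C)C2=O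
F4 | step 4 | geranyl methyl carbonate | CC(C)=CCC/C(C)=C/COC(=O)OC
F5 | step 3 | 2,6-dimethoxy-1,4-benzoquinone | COC1=CC(=O)C=C(OC)C1=O
F6 | step 3 | 2-hydroxy-6-methoxy-1,4-benzoquinone | OC1=CC(=O)C=C(OC)C1=O
F7 | step 3 | 3-geranyl-2-hydroxy-6-methoxy-1,4-benzoquinone | CC(C)=CCC/C(C)=C/CC1=C(O)C(=O)C(OC)=CC1=O
F8 | step 3 | 3-geranyl-6-methoxybenzene-1,2,4-triol | CC(C)=CCC/C(C)=C/Cc1c(O)c(O)c(OC)cc1O
F9 | step 3 | 3-geranyl-6-methoxy-5-prenylbenzene-1,2,4-triol | CC(C)=CCC/C(C)=C/Cc1c(O)c(O)c(OC)c(CC=C(C)C)c1O
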